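The 7-benzyl-8-oxyquinolinone is read as the aromatic tautomer of a 7-benzylidene-6,7-dihydro-5H-quinolin-8-one. The benzylic CH2–C7 bond is therefore made by a Claisen–Schmidt condensation between O-benzylvanillin and 3-methoxy-6,7-dihydroquinoline-2,8(1H,5H)-dione, and base in the same pot moves the exocyclic double bond into the carbocycle (C5–C8), which aromatises. The step exploits the ortho pair C7–C8(O) of the benzo ring: C7 is the only enolisable carbon next to the C8 ketone, so one operation joins the halves without regiochemical choice, builds the arene and releases O8 as the only free phenol for sulfation. The ketone comes in two steps from a bromo-enal and methoxyacetamide.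

Key step: step 3

Remark: the target has no stereocentre and no stereogenic double bond, so it is one achiral compound; it is drawn as the free hydrogen sulfate, and the aryl sulfates 9 and 10 are handled as sodium salts (drawn in the acid form), the acid being released at the end on an H+ resin in the cold.

Step 1
Reactants: 1 2-bromocyclohex-1-ene-1-carbaldehyde; 2 2-methoxyacetamide
Product: 4 3-methoxy-5,6,7,8-tetrahydroquinolin-2(1H)-one, via N-(2-formylcyclohex-1-en-1-yl)-2-methoxyacetamide 3 (not isolated)
Conditions: Pd2(dba)3 (2.5 mol%), Xantphos (7.5 mol%), Cs2CO3 (2.5 equiv), 1,4-dioxane, 100 °C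
Reagents that add atoms: none
Why: Buchwald-type Pd-catalysed amidation of the vinyl bromide should give enamide 3, whose methoxyacetyl CH2 then condenses with the neighbouring aldehyde under the same carbonate base (intramolecular aldol condensation of the Friedländer/Camps type) to close the 2-pyridone.

Step 2
Reactants: 4 3-methoxy-5,6,7,8-tetrahydroquinolin-2(1H)-one
Product: 5 3-methoxy-6,7-dihydroquinoline-2,8(1H,5H)-dione
Conditions: SeO2 (1.1 equiv), wet 1,4-dioxane, 90 °C
Reagents that add atoms: selenium dioxide, O=[Se]=O
Why: Riley oxidation, in which the ene reaction of SeO2 at the nucleophilic C4a of the C4a=C8a enamide bond removes the allylic hydrogen from C8 and the [2,3] shift places oxygen on C8, the position at which 6-alkyl-2-pyridones and 2-alkylpyridines are oxidised.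

Step 3
Reactants: 5 3-methoxy-6,7-dihydroquinoline-2,8(1H,5H)-dione; 6 4-(benzyloxy)-3-methoxybenzaldehyde
Product: 8 7-[4-(benzyloxy)-3-methoxybenzyl]-8-hydroxy-3-methoxyquinolin-2(1H)-one, via benzylidene ketone 7 (not isolated)
Conditions: KOtBu (3.5 equiv), DMSO–t-BuOH, rt then 80 °C, Ar; aq. HCl
Reagents that add atoms: none
Why: Claisen–Schmidt aldol condensation of the C7 enolate of 5 with the non-enolisable aldehyde 6 forms the exocyclic C7=CH alkene of 7; base then moves this alkene into the ring by deprotonation at C6 and reprotonation at the exocyclic carbon, and loss of a C5 proton from the resulting dienone gives the 8-phenoxide directly. The closest known reaction type is the base- or RhCl3-mediated conversion of 2-benzylidene-1-tetralones (or of 1-tetralone plus an aryl aldehyde) into 2-benzyl-1-naphthols. No ring is closed: the existing C4a–C5–C6–C7–C8–C8a carbocycle is aromatised, which drives the sequence and makes it irreversible. No stereocentre is formed, and the E/Z geometry of 7 disappears in the product. The step needs regioselectivity for C7, which the substrate secures because C7 is the only enolisable carbon next to the C8 ketone (C8a is sp2) and 6 cannot enolise. It also needs the guaiacyl oxygen to stay masked, and the benzyl ether is inert to alkoxide, so O8 should emerge as the only free phenol.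

Step 4
Reactants: 8 7-[4-(benzyloxy)-3-methoxybenzyl]-8-hydroxy-3-methoxyquinolin-2(1H)-one
Product: 9 7-[4-(benzyloxy)-3-methoxybenzyl]-3-methoxy-2-oxo-1,2-dihydroquinolin-8-yl hydrogen sulfate
Conditions: SO3·pyridine (3 equiv), pyridine, 50 °C; aq. NaHCO3 work-up, C18 (sodium salt)
Reagents that add atoms: sulfur trioxide–pyridine complex, [O-]S(=O)(=O)[n+]1ccccc1
Why: O-sulfation of a phenol with the SO3·pyridine complex should take place at the only free phenol (O8), since the guaiacyl oxygen is benzylated and any sulfonation of the lactam is reversed on aqueous work-up.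

Step 5
Reactants: 9 7-[4-(benzyloxy)-3-methoxybenzyl]-3-methoxy-2-oxo-1,2-dihydroquinolin-8-yl hydrogen sulfate
Product: 10 scolopendrine, 7-(4-hydroxy-3-methoxybenzyl)-3-methoxy-2-oxo-1,2-dihydroquinolin-8-yl hydrogen sulfate
Conditions: H2 (1 atm), 10% Pd/C, MeOH–H2O, rt (sodium salt); then Dowex 50W (H+ form), 0 °C, lyophilise
Reagents that add atoms: none
Why: Catalytic hydrogenolysis of the benzyl aryl ether should leave the aryl sulfate monoester salt, the diarylmethane CH2 and the 2-quinolinone untouched at 1 atm and room temperature.

Compound list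
1 | 2-bromocyclohex-1-ene-1-carbaldehyde | O=CC1=C(Br)CCCC1 | starting material
2 | 2-methoxyacetamide | COCC(N)=O | starting material
3 | N-(2-formylcyclohex-1-en-1-yl)-2-methoxyacetamide | COCC(=O)NC1=C(C=O)CCCC1 | intermediate
4 | 3-methoxy-5,6,7,8-tetrahydroquinolin-2(1H)-one | COc1cc2CCCCc2[nH]c1=O | intermediate
5 | 3-methoxy-6,7-dihydroquinoline-2,8(1H,5H)-dione | COc1cc2CCCC(=O)c2[nH]c1=O | intermediate
6 | 4-(benzyloxy)-3-methoxybenzaldehyde (O-benzylvanillin) | COc1cc(C=O)ccc1OCc1ccccc1 | starting material
7 | (E)-7-[4-(benzyloxy)-3-methoxybenzylidene]-3-methoxy-6,7-dihydroquinoline-2,8(1H,5H)-dione | COc1cc2CC/C(=C\c3ccc(OCc4ccccc4)c(OC)c3)C(=O)c2[nH]c1=O | intermediate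
8 | 7-[4-(benzyloxy)-3-methoxybenzyl]-8-hydroxy-3-methoxyquinolin-2(1H)-one | COc1cc2ccc(Cc3ccc(OCc4ccccc4)c(OC)c3)c(O)c2[nH]c1=O | intermediate
9 | 7-[4-(benzyloxy)-3-methoxybenzyl]-3-methoxy-2-oxo-1,2-dihydroquinolin-8-yl hydrogen sulfate | COc1cc2ccc(Cc3ccc(OCc4ccccc4)c(OC)c3)c(OS(=O)(=O)O)c2[nH]c1=O | intermediate
10 | scolopendrine, 7-(4-hydroxy-3-methoxybenzyl)-3-methoxy-2-oxo-1,2-dihydroquinolin-8-yl hydrogen sulfate | COc1cc(Cc2ccc3cc(OC)c(=O)[nH]c3c2OS(=O)(=O)O)ccc1O | target

Total step count: 5
Longest linear sequence: 5 steps (1 → 4 → 5 → 8 → 9 → 10)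

Steps most likely to fail

Step 2. The oxidation may attack the other ring methylene (C5), or run on at C7 of the product ketone to a 7,8-dione or to dehydrogenation. Fallback, setting out from 4 and coming back at 5: n-BuLi (2.2 equiv) in THF at −78 to 0 °C should form the N,C8-dianion (lateral lithiation as for 6-alkyl-2-pyridones). Hydroxylation of this dianion with 2-(phenylsulfonyl)-3-phenyloxaziridine (O=S(=O)(c1ccccc1)N1OC1c1ccccc1) should give racemic 8-hydroxy-3-methoxy-5,6,7,8-tetrahydroquinolin-2(1H)-one F1. Oxidation of this activated alcohol with MnO2 in CH2Cl2 at room temperature should then give 5.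

Step 3. The N-deprotonated pyridonate may lower the acidity at C7 so far that the aldol condensation stalls, or the sequence may stop at the exocyclic enone 7 without isomerising. The electron-rich phenoxide may also degrade oxidatively. Fallback, setting out from 5 and coming back at 8: LDA (2.2 equiv) in THF–DMPU at −78 °C followed by 4-(benzyloxy)-3-methoxybenzyl bromide (COc1cc(CBr)ccc1OCc1ccccc1) should alkylate the C7 enolate to give racemic 7-[4-(benzyloxy)-3-methoxybenzyl]-3-methoxy-6,7-dihydroquinoline-2,8(1H,5H)-dione F2. Aerobic Pd(II) dehydrogenation of this tetralone-type ketone (Pd(TFA)2, 2-(dimethylamino)pyridine, TsOH, O2, DMSO, 80 °C) should then aromatise the carbocycle and give 8.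

Step 1. The bromo-enal may decompose under carbonate at 100 °C before C–N coupling, or the amidate of 3 may fail to close the ring. Fallback, setting out from 1 and coming back at 4: NH3 in MeOH (sealed tube, rt) should displace the vinylic bromide by addition–elimination to give 2-aminocyclohex-1-ene-1-carbaldehyde F3. Acylation with methoxyacetyl chloride (COCC(Cl)=O) and pyridine in CH2Cl2 should give 3, now isolated. KOtBu in THF (rt to 60 °C) should then effect the aldol ring closure to 4.

Further compounds
F1 | step 2 | (±)-8-hydroxy-3-methoxy-5,6,7,8-tetrahydroquinolin-2(1H)-one | COc1cc2CCCC(O)c2[nH]c1=O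
F2 | step 3 | (±)-7-[4-(benzyloxy)-3-methoxybenzyl]-3-methoxy-6,7-dihydroquinoline-2,8(1H,5H)-dione | COc1cc2CCC(Cc3ccc(OCc4ccccc4)c(OC)c3)C(=O)c2[nH]c1=O
F3 | step 1 | 2-aminocyclohex-1-ene-1-carbaldehyde | NC1=C(C=O)CCCC1
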